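## The problem

The target, 15, is a (2S)-flavanone. A phloroglucinol-type ring A is fused to the dihydropyranone ring C, which carries the 4-hydroxy-3-methoxyphenyl ring B at C2. Ring A bears a 1,1-dimethylallyl group at C6, between the hydroxyls on C5 and C7.

- **Regiochemistry.** C6 and C8 differ only in which of the two oxygens ortho to the acyl carbon becomes O1. A chalcone cyclisation leaves this choice open, so it has to be settled before ring C exists.
- **Quaternary carbon.** C1'' sits on an aromatic carbon between two oxygens. A sigmatropic shift can build it; direct alkylation cannot.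
- **Stereocentre.** C2 is the only stereocentre, so nothing in the molecule can relay to it and it must come from a catalyst. It is also fragile: base opens ring C by retro-oxa-Michael reaction, and the para oxygen of ring B helps the benzylic C2–O1 bond to ionise.
- **Sensitive groups.** The vinyl group next to two phenols rules out hydrogenolysis and strong acid. Three phenols must be unmasked at the end under mild conditions.
- **Enabling feature.** C4 is a ketone carbon bound to ring A, and C3 is a methylene next to the O-benzylic C2. The C3–C4 bond can therefore be drawn as the union of an enol ether alkene and a 1-arylallyl ether alkene. The third alkene, on quaternary C1'', is too shielded and too far away to take part.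

## Retrosynthesis

**15 to 13 (through 14).** No skeletal bond is cut. The C4 ketone is written as a silyl enol ether, O5 as a silyl ether, and O7 and O4' as methoxymethyl ethers, giving the 2H-chromene 13. Silicon on O4 and O5 and acetals on the other two oxygens all fall to one mild protic treatment. The enol ether is cleaved by protonation at C3, so no enolate forms and ring C has no route to open. Nothing needs hydrogen or strong base.

**13 to 12.** The C3=C4 double bond is cut, which opens ring C to the triene 12 and adds one methylene to each alkene carbon. This is preferred over the neighbouring cuts: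
- Cutting O1–C2 (oxa-Michael) leaves the C6/C8 choice and the base-labile stereocentre to the last step.
- Cutting C2–C1' (conjugate arylation of a chromone) needs a chromone with the same C6/C8 ambiguity.
- Cutting C4–C4a (acylation of ring A) has no regiocontrol on a phloroglucinol.

In 12 the stereocentre is already in place as an allylic aryl ether and is not part of the reacting bonds. The forward step must join a monosubstituted and a 1,1-disubstituted alkene and ignore the neopentyl-type vinyl group.

**12 to 11.** Two O–Si bonds are cut, giving the hydroxy ketone 11. Phenol and ketone are silylated together in one operation. The crowded O5 is protected without any need to tell it apart from another hydroxyl, because it is the only one left. The forward step needs a base strong enough for the methyl ketone and mild enough for the allylic ether.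

**11 to 6 and 10.** The O1–C2 bond is cut to the dihydroxyacetophenone 6 and the cinnamyl carbonate 10. Making this bond by asymmetric allylic substitution sets C2 and, in the same event, decides C6 versus C8. Of the two chelated hydroxyls of 6, only the one remote from the tert-alkyl group is accessible. The precursors are an achiral ketone and an achiral carbonate. The forward reaction must be selective for the branched ether and for one face.

**6 to 5, 3, 1 and 2.** The acetal on O7 is removed to give the triol 5. The aryl–C1'' bond is then traced back through dienone 4 to the prenyl ether 3, and 3 to 1 and 2. In 3 the two positions ortho to the ether oxygen are equivalent and the para position carries the acetyl group, so the [3,3] shift has one outcome. The forward sequence needs the para hydroxyl of 1 and of 5 to react ahead of the chelated ones. Its higher acidity makes that likely.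

**10 to 9, 8 and 7.** The carbonate is cut to the allylic alcohol 9, which comes from ester 8 by reduction and from 7 by one protection that caps both the phenol and the acid. Ring B thus arrives with its oxygenation pattern and its E-alkene intact.

## Roads not taken

**Alternative 1: enzymatic assembly of rings A and C.**
- *Cut:* C4–C4a, C5–C6, C7–C8, C4a–C8a and O1–C2.
- *Key step:* 7 is activated by a CoA ligase and extended by chalcone synthase with three units from malonic acid A2. Chalcone isomerase then closes ring C to (2S)-homoeriodictyol A1.
- *Merits:* in step count and enantiopurity this road is clearly better than the chosen one. It is one pot, uses no protecting groups, and the 2S configuration is set by an enzyme.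
- *Weak points:* A1 lacks the C6 substituent. Adding it late means O-prenylation and a thermal Claisen shift on a finished flavanone with three free phenols, two competing ortho positions (C6 and C8), and a stereocentre that racemises through the chalcone when heated with base.
- *Comparison:* the chosen plan is longer, but the tert-alkyl group is installed on the symmetric ketone 3, where there is only one possible site, and before C2 exists.

**Alternative 2: photochemical Wolff benzannulation of ring A.**
- *Cut:* C8–C8a, C5–C6, C7–C8 and C4a–C5.
- *Key step:* irradiating the diazoketone A3 with the siloxyalkyne A4 starts a cascade of Wolff rearrangement, [2+2] addition, four-electron ring opening and six-electron closure. It gives the bis-silylated flavanone A5, one desilylation from 15.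
- *Merits:* the placement of every ring A substituent is encoded in the two partners, and the product is closer to the target than 13. In convergence at the end this road is as good as the chosen one or better.
- *Weak points:* A3 is a chiral 2-aryl-dihydropyranone carrying a diazoacetyl group and needs its own asymmetric synthesis. A4 has a quaternary propargylic carbon that slows the [2+2] step. The cascade needs light and heat, and a flavanone with a free C5 hydroxyl does not tolerate either well.
- *Comparison:* the chosen plan uses three commodity starting materials, a catalytic asymmetric step with close precedent and no diazo compound. It pays with two extra protecting-group operations.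

**Alternative 3: asymmetric cycloaddition of an ortho-quinone methide equivalent.**
- *Cut:* C3–C4 and O1–C2.
- *Key step:* salicylaldehyde A6, the silylated vinylguaiacol A7 and trimethyl orthoformate A8 react under a confined chiral Brønsted acid to give the cis-4-methoxyflavan A9.
- *Merits:* two bonds and ring C form in the step that sets C2. The chosen plan's key step forms one bond and sets no stereocentre, so this road is better on that count.
- *Weak points:* A9 has the wrong oxidation level at C4, so the ether must be hydrolysed and the alcohol oxidised next to an electron-rich ring. A6 needs the crowded hydroxyl silylated and the open one left free, which is the reverse of what sterics deliver. A7 polymerises readily under strong acid.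
- *Comparison:* in the chosen plan sterics sort the hydroxyls of 6 in the right direction, and C4 already has the ketone oxidation level as an enol ether.

Key step: step 9

Assumption: with aryl-substituted allyl carbonates, the iridium complex of the (Sa,Sc,Sc) phosphoramidite is taken to deliver the phenoxide to the face that gives the (S) ether. If the sense is the opposite, the (Ra,Rc,Rc) ligand is used and nothing else changes.

## Route

Step 1
Reactants: 1 2,4,6-trihydroxyacetophenone; 2 prenyl bromide
Product: 3 1-[2,6-dihydroxy-4-(3-methylbut-2-enyloxy)phenyl]ethanone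
Conditions: K2CO3, acetone, reflux
Reagents that add atoms: none
Why: Williamson ether synthesis; the hydroxyl para to the acetyl group is the most acidic and is not hydrogen-bonded, so carbonate should alkylate it ahead of the two chelated hydroxyls.

Step 2
Reactants: 3 1-[2,6-dihydroxy-4-(3-methylbut-2-enyloxy)phenyl]ethanone
Product: 5 1-[2,4,6-trihydroxy-3-(2-methylbut-3-en-2-yl)phenyl]ethanone, via Claisen dienone 4 (not isolated)
Conditions: PhNEt2, 190 °C, argon
Reagents that add atoms: none
Why: Aromatic Claisen rearrangement; the [3,3] shift bonds the dimethyl-substituted allyl terminus to the ortho carbon and 4 tautomerises to the phenol. The two ortho positions of 3 are equivalent and the para position is blocked by the acetyl group, so only one constitution can form.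

Step 3
Reactants: 5 1-[2,4,6-trihydroxy-3-(2-methylbut-3-en-2-yl)phenyl]ethanone
Product: 6 1-[2,6-dihydroxy-4-(methoxymethoxy)-3-(2-methylbut-3-en-2-yl)phenyl]ethanone
Conditions: MOMCl (1.05 equiv), i-Pr2NEt, CH2Cl2, −20 to 0 °C
Reagents that add atoms: chloromethyl methyl ether, COCCl
Why: Acetal-type O-alkylation of a phenol; the para hydroxyl is much more acidic than the chelated ones, so a weak amine base and one equivalent of a small electrophile should react there despite the neighbouring quaternary carbon.

Step 4
Reactants: 7 ferulic acid
Product: 8 methoxymethyl (E)-3-[3-methoxy-4-(methoxymethoxy)phenyl]prop-2-enoate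
Conditions: MOMCl (2.5 equiv), i-Pr2NEt, CH2Cl2, 0 °C to rt
Reagents that add atoms: chloromethyl methyl ether, COCCl
Why: O-alkylation of phenoxide and carboxylate with the same reagent; the phenol is capped and the acid is turned into a reducible ester in one operation.

Step 5
Reactants: 8 methoxymethyl (E)-3-[3-methoxy-4-(methoxymethoxy)phenyl]prop-2-enoate
Product: 9 (E)-3-[3-methoxy-4-(methoxymethoxy)phenyl]prop-2-en-1-ol
Conditions: i-Bu2AlH, CH2Cl2, −78 °C; Rochelle salt work-up
Reagents that add atoms: none
Why: 1,2-Hydride reduction of an α,β-unsaturated ester to the allylic alcohol; i-Bu2AlH at low temperature leaves the alkene and the aryl acetal untouched.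

Step 6
Reactants: 9 (E)-3-[3-methoxy-4-(methoxymethoxy)phenyl]prop-2-en-1-ol
Product: 10 (E)-3-[3-methoxy-4-(methoxymethoxy)phenyl]prop-2-enyl methyl carbonate
Conditions: ClCO2Me, pyridine, CH2Cl2, 0 °C
Reagents that add atoms: methyl chloroformate, COC(=O)Cl
Why: Acylation of a primary allylic alcohol to the carbonate, the standard leaving group for iridium-catalysed allylic substitution.

Step 7
Reactants: 6 1-[2,6-dihydroxy-4-(methoxymethoxy)-3-(2-methylbut-3-en-2-yl)phenyl]ethanone; 10 (E)-3-[3-methoxy-4-(methoxymethoxy)phenyl]prop-2-enyl methyl carbonate
Product: 11 1-[2-hydroxy-6-{[(1S)-1-[3-methoxy-4-(methoxymethoxy)phenyl]prop-2-en-1-yl]oxy}-4-(methoxymethoxy)-3-(2-methylbut-3-en-2-yl)phenyl]ethanone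
Conditions: [Ir(cod)Cl]2 (2 mol%), (Sa,Sc,Sc)-binaphthyl N,N-bis(1-phenylethyl)phosphoramidite (4 mol%), n-PrNH2 pre-activation; K3PO4, THF, rt to 40 °C
Reagents that add atoms: none
Why: Iridium-catalysed asymmetric allylic etherification; the phenoxide attacks the aryl-substituted terminus of the allyl iridium complex from outside the metal, giving the branched ether, and the phosphoramidite fixes the face and hence the S configuration. Of the two chelated hydroxyls only the one away from the tert-alkyl group is accessible, which also settles C6 versus C8.

Step 8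
Reactants: 11 1-[2-hydroxy-6-{[(1S)-1-[3-methoxy-4-(methoxymethoxy)phenyl]prop-2-en-1-yl]oxy}-4-(methoxymethoxy)-3-(2-methylbut-3-en-2-yl)phenyl]ethanone
Product: 12 triethyl({1-[2-{[(1S)-1-[3-methoxy-4-(methoxymethoxy)phenyl]prop-2-en-1-yl]oxy}-4-(methoxymethoxy)-5-(2-methylbut-3-en-2-yl)-6-(triethylsilyloxy)phenyl]ethenyl}oxy)silane
Conditions: KN(SiMe3)2 (2.5 equiv), THF, −78 °C; Et3SiCl, −78 to 0 °C; product handled on Et3N-treated silica
Reagents that add atoms: chlorotriethylsilane, CC[Si](Cl)(CC)CC
Why: Double deprotonation of phenol and methyl ketone followed by O-silylation (silyl enol ether formation); the ketone has a single enolisable position and the amide base is too weak to remove the allylic benzylic hydrogen at C2.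

Step 9
Reactants: 12 triethyl({1-[2-{[(1S)-1-[3-methoxy-4-(methoxymethoxy)phenyl]prop-2-en-1-yl]oxy}-4-(methoxymethoxy)-5-(2-methylbut-3-en-2-yl)-6-(triethylsilyloxy)phenyl]ethenyl}oxy)silane
Product: 13 (2S)-2-[3-methoxy-4-(methoxymethoxy)phenyl]-7-(methoxymethoxy)-6-(2-methylbut-3-en-2-yl)-4,5-bis(triethylsilyloxy)-2H-chromene
Conditions: second-generation Grubbs catalyst RuCl2(=CHPh)(PCy3)(H2IMes) (5–10 mol%), 1,4-benzoquinone (10 mol%), CH2Cl2 (0.005 M), 40 °C, dark, argon sparge
Reagents that add atoms: none
Why: Ring-closing olefin metathesis: the ruthenium benzylidene should exchange onto the monosubstituted allylic ether alkene, add across the 1,1-disubstituted silyl enol ether alkene with the metal on its CH2 end, and open the ruthenacyclobutane to form C3=C4 and a ruthenium methylidene that leaves as ethylene. The closest known reactions are the ring-closing metathesis of silyl enol ethers to cyclic silyl enol ethers, including N-allyl-2-(1-silyloxyvinyl)anilines to 4-silyloxy-1,2-dihydroquinolines, and of allyl 2-vinylphenyl ethers to 2H-chromenes. Ring C closes as a six-membered ring through an endocyclic trisubstituted enol ether double bond, helped by the ortho placement of the two alkenes on ring A. No stereocentre is formed; C2, set in step 7, lies outside the reacting bonds and should be kept. The step needs chemoselectivity among three terminal alkenes: the vinyl group on quaternary C1'' has no partner within reach and, as a neopentyl-type alkene, dimerises very slowly, while high dilution suppresses coupling between molecules. 1,4-Benzoquinone intercepts ruthenium hydrides that would move the allylic double bond towards C2. The mild temperature in the dark keeps the allyl aryl ether below its Claisen threshold and the chromene away from electrocyclic opening.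

Step 10
Reactants: 13 (2S)-2-[3-methoxy-4-(methoxymethoxy)phenyl]-7-(methoxymethoxy)-6-(2-methylbut-3-en-2-yl)-4,5-bis(triethylsilyloxy)-2H-chromene
Product: 15 (2S)-5,7-dihydroxy-2-(4-hydroxy-3-methoxyphenyl)-6-(2-methylbut-3-en-2-yl)-2,3-dihydro-4H-chromen-4-one, via bis-MOM flavanone 14 (not isolated)
Conditions: HCl (3 M aq.), MeOH/THF, 0 to 40 °C
Reagents that add atoms: none
Why: Acid hydrolysis of the silyl enol ether by protonation at C3 and of the aryl silyl ether gives 14, and acetal methanolysis then frees O7 and O4'. No enolate is formed, so the retro-oxa-Michael path to racemisation is closed, and the vinyl group would need a secondary cation to react and should survive dilute acid.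

## Compound list

1 | 2,4,6-trihydroxyacetophenone | CC(=O)c1c(O)cc(O)cc1O | starting material
2 | prenyl bromide (1-bromo-3-methylbut-2-ene) | CC(C)=CCBr | starting material
3 | 1-[2,6-dihydroxy-4-(3-methylbut-2-enyloxy)phenyl]ethanone | CC(=O)c1c(O)cc(OCC=C(C)C)cc1O | intermediate
4 | 4-acetyl-3,5-dihydroxy-6-(2-methylbut-3-en-2-yl)cyclohexa-2,4-dien-1-one (racemic Claisen dienone, not isolated) | CC(=O)C1=C(O)C(C(C)(C)C=C)C(=O)C=C1O | intermediate
5 | 1-[2,4,6-trihydroxy-3-(2-methylbut-3-en-2-yl)phenyl]ethanone | CC(=O)c1c(O)cc(O)c(C(C)(C)C=C)c1O | intermediate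
6 | 1-[2,6-dihydroxy-4-(methoxymethoxy)-3-(2-methylbut-3-en-2-yl)phenyl]ethanone | CC(=O)c1c(O)cc(OCOC)c(C(C)(C)C=C)c1O | intermediate
7 | ferulic acid | COc1cc(/C=C/C(=O)O)ccc1O | starting material
8 | methoxymethyl (E)-3-[3-methoxy-4-(methoxymethoxy)phenyl]prop-2-enoate | COCOC(=O)/C=C/c1ccc(OCOC)c(OC)c1 | intermediate
9 | (E)-3-[3-methoxy-4-(methoxymethoxy)phenyl]prop-2-en-1-ol | OC/C=C/c1ccc(OCOC)c(OC)c1 | intermediate
10 | (E)-3-[3-methoxy-4-(methoxymethoxy)phenyl]prop-2-enyl methyl carbonate | COC(=O)OC/C=C/c1ccc(OCOC)c(OC)c1 | intermediate
11 | 1-[2-hydroxy-6-{[(1S)-1-[3-methoxy-4-(methoxymethoxy)phenyl]prop-2-en-1-yl]oxy}-4-(methoxymethoxy)-3-(2-methylbut-3-en-2-yl)phenyl]ethanone | C=C[C@@H](c1ccc(OCOC)c(OC)c1)Oc1cc(OCOC)c(C(C)(C)C=C)c(O)c1C(C)=O | intermediate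
12 | triethyl({1-[2-{[(1S)-1-[3-methoxy-4-(methoxymethoxy)phenyl]prop-2-en-1-yl]oxy}-4-(methoxymethoxy)-5-(2-methylbut-3-en-2-yl)-6-(triethylsilyloxy)phenyl]ethenyl}oxy)silane | C=C[C@@H](c1ccc(OCOC)c(OC)c1)Oc1cc(OCOC)c(C(C)(C)C=C)c(O[Si](CC)(CC)CC)c1C(=C)O[Si](CC)(CC)CC | intermediate
13 | (2S)-2-[3-methoxy-4-(methoxymethoxy)phenyl]-7-(methoxymethoxy)-6-(2-methylbut-3-en-2-yl)-4,5-bis(triethylsilyloxy)-2H-chromene | C=CC(C)(C)c1c(OCOC)cc2c(c1O[Si](CC)(CC)CC)C(O[Si](CC)(CC)CC)=C[C@@H](c1ccc(OCOC)c(OC)c1)O2 | intermediate
14 | (2S)-5-hydroxy-2-[3-methoxy-4-(methoxymethoxy)phenyl]-7-(methoxymethoxy)-6-(2-methylbut-3-en-2-yl)-2,3-dihydro-4H-chromen-4-one (not isolated) | C=CC(C)(C)c1c(OCOC)cc2c(c1O)C(=O)C[C@@H](c1ccc(OCOC)c(OC)c1)O2 | intermediate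
15 | (2S)-5,7-dihydroxy-2-(4-hydroxy-3-methoxyphenyl)-6-(2-methylbut-3-en-2-yl)-2,3-dihydro-4H-chromen-4-one (CNP0279383.1) | C=CC(C)(C)c1c(O)cc2c(c1O)C(=O)C[C@@H](c1ccc(O)c(OC)c1)O2 | target

## Step count and risks

Total step count: 10. Longest linear sequence: 7 steps (steps 1, 2, 3, 7, 8, 9, 10 from 1; equally steps 4 to 10 from 7).

**Step 9 (key step).**
- *Risk:* slow ring closure. The enol ether alkene stands twisted between two ortho substituents and must turn into the plane of ring A against the neighbouring triethylsilyl ether. Metathesis between molecules at the allylic ether alkene, catalyst decay, and hydride-mediated migration of the allylic double bond (which would erase C2) could then take over.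
- *Fallback:* it sets out from 11. The dianion of 11 is made as in step 8 and quenched with i-Pr2SiCl2. This should give the cyclic silylene enol ether (S)-5-{[1-(3-methoxy-4-(methoxymethoxy)phenyl)prop-2-enyl]oxy}-7-(methoxymethoxy)-4-methylidene-8-(2-methylbut-3-en-2-yl)-2,2-di(propan-2-yl)-4H-1,3,2-benzodioxasiline F1. In F1 the exocyclic methylene is held in the ring plane facing the allylic ether, as in an allyl 2-vinylphenyl ether. Ring-closing metathesis under the conditions of step 9 would give the O4,O5-(diisopropylsilanediyl)-bridged (2S)-2H-chromene-4,5-diol derivative F2, which has no peri repulsion. The conditions of step 10 return F2 to the route at 14, and then 15.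

**Step 7.**
- *Risk:* sluggish O-allylation by a chelated, ortho-acylated phenoxide; competing C-allylation of the electron-rich ring; and re-ionisation of the electron-rich branched ether by the catalyst, with drift to the linear isomer and loss of enantiopurity.
- *Fallback:* it sets out from 9 and 6. 1,1'-Carbonyldiimidazole converts 9 into (E)-3-[3-methoxy-4-(methoxymethoxy)phenyl]prop-2-enyl imidazole-1-carboxylate F3. F3 acylates the accessible hydroxyl of 6 to give 2-acetyl-3-hydroxy-5-(methoxymethoxy)-4-(2-methylbut-3-en-2-yl)phenyl (E)-3-[3-methoxy-4-(methoxymethoxy)phenyl]prop-2-enyl carbonate F4. Enantioselective iridium-catalysed decarboxylative allylic etherification of F4 with the same ligand generates phenoxide and allyl complex as an ion pair without added base. It returns to the route at 11.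

**Step 2.**
- *Risk:* heterolysis of the prenyl–oxygen bond, since the phenoxide is a good leaving group, with loss or 1,3-shift of the prenyl group. The product may also react further on heating, by the abnormal Claisen pathway through a free ortho hydroxyl or by ring closure onto a flanking hydroxyl.
- *Fallback:* it sets out from 3. The rearrangement is run in PhNEt2 with Ac2O and NaOAc, so that the hydroxyls are acetylated in the flask and the new phenol is trapped as it forms. This gives 2-acetyl-4-(2-methylbut-3-en-2-yl)benzene-1,3,5-triyl triacetate F5. K2CO3 in MeOH returns to the route at 5.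

**Step 3.**
- *Risk:* incomplete site selectivity between the acidic but flanked para hydroxyl and the open chelated hydroxyl, and double alkylation.
- *Fallback:* it sets out from 3. Ac2O and pyridine give 2-acetyl-5-(3-methylbut-2-enyloxy)-1,3-phenylene diacetate F6. Claisen rearrangement gives 2-acetyl-5-hydroxy-4-(2-methylbut-3-en-2-yl)-1,3-phenylene diacetate F7, whose only free hydroxyl is the one to be protected. MOMCl and i-Pr2NEt give 2-acetyl-5-(methoxymethoxy)-4-(2-methylbut-3-en-2-yl)-1,3-phenylene diacetate F8. K2CO3 in MeOH removes both acetates and returns to the route at 6.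

**Step 10.**
- *Risk:* loss of configuration at C2 by acid-assisted ionisation of the benzylic C2–O1 bond or by ring opening, and Markovnikov addition of a flanking phenol to the vinyl group during prolonged exposure to acid.
- *Fallback:* it sets out from 13. Et3N·3HF in THF removes both silyl groups and 14 is isolated. The acetals are then cleaved without protic acid by ZnBr2 and n-PrSH in CH2Cl2 at 0 °C, returning to the route at 15. This fallback makes no compound beyond the list (F0).

## Further compounds

F1 | step 9 | (S)-5-{[1-(3-methoxy-4-(methoxymethoxy)phenyl)prop-2-enyl]oxy}-7-(methoxymethoxy)-4-methylidene-8-(2-methylbut-3-en-2-yl)-2,2-di(propan-2-yl)-4H-1,3,2-benzodioxasiline | C=C[C@@H](c1ccc(OCOC)c(OC)c1)Oc1cc(OCOC)c(C(C)(C)C=C)c2c1C(=C)O[Si](C(C)C)(C(C)C)O2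
F2 | step 9 | (2S)-4,5-O,O-(diisopropylsilanediyl)-2-[3-methoxy-4-(methoxymethoxy)phenyl]-7-(methoxymethoxy)-6-(2-methylbut-3-en-2-yl)-2H-chromene-4,5-diol | C=CC(C)(C)c1c(OCOC)cc2c3c1O[Si](C(C)C)(C(C)C)OC3=C[C@@H](c1ccc(OCOC)c(OC)c1)O2
F3 | step 7 | (E)-3-[3-methoxy-4-(methoxymethoxy)phenyl]prop-2-enyl 1H-imidazole-1-carboxylate | O=C(OC/C=C/c1ccc(OCOC)c(OC)c1)n1ccnc1
F4 | step 7 | 2-acetyl-3-hydroxy-5-(methoxymethoxy)-4-(2-methylbut-3-en-2-yl)phenyl (E)-3-[3-methoxy-4-(methoxymethoxy)phenyl]prop-2-enyl carbonate | CC(=O)c1c(O)c(C(C)(C)C=C)c(OCOC)cc1OC(=O)OC/C=C/c1ccc(OCOC)c(OC)c1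
F5 | step 2 | 2-acetyl-4-(2-methylbut-3-en-2-yl)benzene-1,3,5-triyl triacetate | CC(=O)c1c(OC(C)=O)cc(OC(C)=O)c(C(C)(C)C=C)c1OC(C)=O
F6 | step 3 | 2-acetyl-5-(3-methylbut-2-enyloxy)-1,3-phenylene diacetate | CC(=O)c1c(OC(C)=O)cc(OCC=C(C)C)cc1OC(C)=O
F7 | step 3 | 2-acetyl-5-hydroxy-4-(2-methylbut-3-en-2-yl)-1,3-phenylene diacetate | CC(=O)c1c(OC(C)=O)cc(O)c(C(C)(C)C=C)c1OC(C)=O
F8 | step 3 | 2-acetyl-5-(methoxymethoxy)-4-(2-methylbut-3-en-2-yl)-1,3-phenylene diacetate | CC(=O)c1c(OC(C)=O)cc(OCOC)c(C(C)(C)C=C)c1OC(C)=O
F0 | step 10 | none | none
A1 | alternative 1 | (2S)-homoeriodictyol | O=C1C[C@@H](c2ccc(O)c(OC)c2)Oc2cc(O)cc(O)c21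
A2 | alternative 1 | malonic acid | O=C(O)CC(=O)O
A3 | alternative 2 | (2S)-6-(2-diazoacetyl)-2-[3-methoxy-4-(triisopropylsilyloxy)phenyl]-2,3-dihydro-4H-pyran-4-one | [N-]=[N+]=CC(=O)C1=CC(=O)C[C@@H](c2ccc(O[Si](C(C)C)(C(C)C)C(C)C)c(OC)c2)O1
A4 | alternative 2 | [(3,3-dimethylpent-4-en-1-yn-1-yl)oxy]triisopropylsilane | C=CC(C)(C)C#CO[Si](C(C)C)(C(C)C)C(C)C
A5 | alternative 2 | (2S)-5-hydroxy-2-[3-methoxy-4-(triisopropylsilyloxy)phenyl]-6-(2-methylbut-3-en-2-yl)-7-(triisopropylsilyloxy)-2,3-dihydro-4H-chromen-4-one | C=CC(C)(C)c1c(O[Si](C(C)C)(C(C)C)C(C)C)cc2c(c1O)C(=O)C[C@@H](c1ccc(O[Si](C(C)C)(C(C)C)C(C)C)c(OC)c1)O2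
A6 | alternative 3 | 2,4-bis(tert-butyldimethylsilyloxy)-6-hydroxy-3-(2-methylbut-3-en-2-yl)benzaldehyde | O=Cc1c(O)cc(O[Si](C)(C)C(C)(C)C)c(C(C)(C)C=C)c1O[Si](C)(C)C(C)(C)C
A7 | alternative 3 | tert-butyl(4-ethenyl-2-methoxyphenoxy)dimethylsilane | C=Cc1ccc(O[Si](C)(C)C(C)(C)C)c(OC)c1
A8 | alternative 3 | trimethyl orthoformate | COC(OC)OC
A9 | alternative 3 | (2S,4S)-5,7-bis(tert-butyldimethylsilyloxy)-2-[4-(tert-butyldimethylsilyloxy)-3-methoxyphenyl]-4-methoxy-6-(2-methylbut-3-en-2-yl)chromane (2,4-cis) | C=CC(C)(C)c1c(O[Si](C)(C)C(C)(C)C)cc2c(c1O[Si](C)(C)C(C)(C)C)[C@@H](OC)C[C@@H](c1ccc(O[Si](C)(C)C(C)(C)C)c(OC)c1)O2
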